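## Plan

1. Cuts (locants C1–C7a of the octahydroindene core, ring A = bromodimethylcyclohexylidene ring): C7–CH3; C4–C5 together with C3a–C7a; C6–C7; C1–C7a; the bond from the ring-A carbinol carbon to an alkyne; ring A itself by an O→C shift of a lactone-derived enol ether.
2. Enabling feature: in the cyclohexane ring the edge C3a(CH3)–C4(Br), methyl and bromine cis, is a latent (E)-1-bromo-2-methylalkene. The edge C5–C6–C7(O)–C7a is a latent 2-silyloxy diene, and the cyclopentane carbons C1–C2–C3 are the three-atom tether between them.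
3. Forward: ring-A ketone 4 and bromoenyne 10 are made separately and joined by acetylide addition. Alkyne reduction and a Johnson–Claisen rearrangement give the open chain, which is turned into a vinyl ketone and its silyl dienol ether. One intramolecular Diels–Alder reaction then closes the cyclopentane and the cyclohexane together; desilylation and methyl addition finish.
4. Stereochemistry: the ring-A C–Br comes from catalytic asymmetric bromolactonisation and C2 from catalytic asymmetric propargylation. The ring-A bromide fixes the carbinol (equatorial attack), and the chair Claisen relays this to C1 and to the E exocyclic alkene. C1 then controls C7a, C3a and C4 in the cycloaddition, and C7 comes from equatorial Grignard attack.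

Key step: step 13

Remark: for the two catalytic asymmetric steps (1 and 4) the catalyst antipode or pseudoenantiomer is taken to be the one that gives the configuration drawn; compounds 1 and 5 and allenylboronic acid pinacol ester are taken as commercial.

## Route

Step 1
Reactants: 1 5-methylhex-4-enoic acid
Product: 2 (5S)-5-bromo-6,6-dimethyloxan-2-one
Conditions: NBS (1.1 equiv), cinchona-alkaloid-derived amino-thiocarbamate organocatalyst (10 mol %), PhMe/CHCl3, −60 °C
Reagents that add atoms: N-bromosuccinimide, `O=C1CCC(=O)N1Br`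
Why: Catalytic enantioselective bromolactonisation, in which the chiral Lewis-basic catalyst delivers Br+ to one alkene face and the carboxylate opens the bromiranium ion at the tertiary carbon (6-endo, Markovnikov), setting the ring-A C–Br stereocentre as S.

Step 2
Reactants: 2 (5S)-5-bromo-6,6-dimethyloxan-2-one
Product: 3 (3S)-3-bromo-2,2-dimethyl-6-methylideneoxane
Conditions: Cp2TiMe2 (2.2 equiv), PhMe, 65 °C, dark
Reagents that add atoms: dimethyltitanocene (Cp2TiMe2), `[CH3-].[CH3-].[Ti+4].c1cc[cH-]c1.c1cc[cH-]c1`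
Why: Petasis methylenation of the lactone carbonyl by the titanium methylidene is non-basic and leaves the secondary bromide and its stereocentre untouched.

Step 3
Reactants: 3 (3S)-3-bromo-2,2-dimethyl-6-methylideneoxane
Product: 4 (4S)-4-bromo-3,3-dimethylcyclohexan-1-one
Conditions: TMSOTf (10 mol %), 2,6-di-tert-butyl-4-methylpyridine (15 mol %), CH2Cl2 (0.02 M), −78 → −40 °C
Reagents that add atoms: none
Why: Proposed new method: silylation of the enol-ether oxygen should trigger heterolysis of the tertiary C–O bond with anchimeric help from the neighbouring bromine, giving a configurationally defined bromonium ion tethered to a silyl enol ether, which recloses through carbon at the tertiary terminus to the cyclohexanone and releases TMSOTf, so the C–Br stereocentre is never broken; the closest known reaction types are the Petasis–Ferrier rearrangement of cyclic enol acetals, Lewis-acid α-tert-alkylation of silyl enol ethers by tertiary halides and the enantiospecific capture of bromonium ions generated by ionisation of β-bromo tertiary leaving groups.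

Step 4
Reactants: 5 3-(trimethylsilyl)prop-2-ynal
Product: 6 (3R)-1-(trimethylsilyl)hexa-1,5-diyn-3-ol
Conditions: allenylboronic acid pinacol ester (1.3 equiv), (R)-3,3'-bis(2,4,6-triisopropylphenyl)-1,1'-binaphthyl-2,2'-diyl hydrogen phosphate (5 mol %), 4 Å MS, PhMe, −30 °C; aq. work-up
Reagents that add atoms: allenylboronic acid pinacol ester, `C=C=CB1OC(C)(C)C(C)(C)O1`
Why: Chiral-phosphoric-acid-catalysed asymmetric propargylboration through a closed six-membered transition state held by the catalyst, which sets the C2 carbinol as R.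

Step 5
Reactants: 6 (3R)-1-(trimethylsilyl)hexa-1,5-diyn-3-ol
Product: 7 (3R)-3-[(tert-butyldimethylsilyl)oxy]-1-(trimethylsilyl)hexa-1,5-diyne
Conditions: TBSCl, imidazole, DMF, rt
Reagents that add atoms: tert-butyldimethylsilyl chloride, `CC(C)(C)[Si](C)(C)Cl`
Why: Standard silylation of a secondary alcohol, chosen because the TBS ether survives every step up to the final fluoride treatment.

Step 6
Reactants: 7 (3R)-3-[(tert-butyldimethylsilyl)oxy]-1-(trimethylsilyl)hexa-1,5-diyne
Product: 9 (3R,5E)-6-bromo-3-[(tert-butyldimethylsilyl)oxy]-5-methyl-1-(trimethylsilyl)hex-5-en-1-yne, via alkenyldimethylalane 8 (not isolated)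
Conditions: Me3Al (2.5 equiv), Cp2ZrCl2 (25 mol %), CH2Cl2, 0 °C → rt; then NBS, THF, −30 °C
Reagents that add atoms: trimethylaluminium, `C[Al](C)C`; N-bromosuccinimide, `O=C1CCC(=O)N1Br`
Why: Zirconium-catalysed syn-carboalumination of the terminal alkyne (Negishi carboalumination) puts methyl on the internal carbon, and bromodealumination with retention gives the E bromoalkene with bromine cis to methyl, while the silyl-capped alkyne stays inert.

Step 7
Reactants: 9 (3R,5E)-6-bromo-3-[(tert-butyldimethylsilyl)oxy]-5-methyl-1-(trimethylsilyl)hex-5-en-1-yne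
Product: 10 (3R,5E)-6-bromo-3-[(tert-butyldimethylsilyl)oxy]-5-methylhex-5-en-1-yne
Conditions: K2CO3 (0.3 equiv), MeOH, 0 °C → rt
Reagents that add atoms: none
Why: Base-mediated methanolysis of the alkynyl C–Si bond (protodesilylation) frees the terminal alkyne without touching the TBS ether or the bromoalkene.

Step 8
Reactants: 10 (3R,5E)-6-bromo-3-[(tert-butyldimethylsilyl)oxy]-5-methylhex-5-en-1-yne; 4 (4S)-4-bromo-3,3-dimethylcyclohexan-1-one
Product: 12 (1R,4S)-4-bromo-1-[(3R,5E)-6-bromo-3-[(tert-butyldimethylsilyl)oxy]-5-methylhex-5-en-1-yn-1-yl]-3,3-dimethylcyclohexan-1-ol, via lithium acetylide 11 (not isolated)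
Conditions: LDA (1.05 equiv), THF, −78 °C; then 4, LaCl3·2LiCl (0.3 equiv), −78 → −30 °C; aq. NH4Cl
Reagents that add atoms: none
Why: 1,2-addition of a lithium acetylide to the ketone, in which the axial methyl of the chair (bromine equatorial) blocks the axial trajectory, so attack is equatorial and the hydroxyl ends axial and cis to bromine (1R), with the lanthanum salt suppressing enolisation.

Step 9
Reactants: 12 (1R,4S)-4-bromo-1-[(3R,5E)-6-bromo-3-[(tert-butyldimethylsilyl)oxy]-5-methylhex-5-en-1-yn-1-yl]-3,3-dimethylcyclohexan-1-ol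
Product: 13 (1R,4S)-4-bromo-1-[(1E,3R,5E)-6-bromo-3-[(tert-butyldimethylsilyl)oxy]-5-methylhexa-1,5-dien-1-yl]-3,3-dimethylcyclohexan-1-ol
Conditions: NaAlH2(OCH2CH2OMe)2 (Red-Al, 2.5 equiv), THF, −20 → 0 °C; aq. Rochelle salt
Reagents that add atoms: none
Why: Hydroxyl-directed trans-hydroalumination of the propargylic alcohol followed by protonolysis gives the E alkene, and the low temperature keeps the alkenylaluminate from eliminating the neighbouring silyloxy group and spares both C–Br bonds.

Step 10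
Reactants: 13 (1R,4S)-4-bromo-1-[(1E,3R,5E)-6-bromo-3-[(tert-butyldimethylsilyl)oxy]-5-methylhexa-1,5-dien-1-yl]-3,3-dimethylcyclohexan-1-ol
Product: 15 ethyl (3R,4R,6E)-7-bromo-3-{(E)-[(4S)-4-bromo-3,3-dimethylcyclohexylidene]methyl}-4-[(tert-butyldimethylsilyl)oxy]-6-methylhept-6-enoate, via mixed ketene acetal 14 (not isolated)
Conditions: MeC(OEt)3 (10 equiv), EtCO2H (10 mol %), xylenes, 135 °C, EtOH distilled off
Reagents that add atoms: triethyl orthoacetate, `CCOC(C)(OCC)OCC`
Why: Johnson–Claisen rearrangement through a chair, in which the new C1–C7a bond forms on the alkene face from which the axial C–O bond departs (setting C1), the E allylic alkene places the C2 branch equatorial, and the ring-A arm remote from the gem-dimethyl group should take the pseudo-axial site so that the exocyclic alkene emerges E.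

Step 11
Reactants: 15 ethyl (3R,4R,6E)-7-bromo-3-{(E)-[(4S)-4-bromo-3,3-dimethylcyclohexylidene]methyl}-4-[(tert-butyldimethylsilyl)oxy]-6-methylhept-6-enoate
Product: 17 (5R,6R,8E)-9-bromo-5-{(E)-[(4S)-4-bromo-3,3-dimethylcyclohexylidene]methyl}-6-[(tert-butyldimethylsilyl)oxy]-8-methylnona-1,8-dien-3-one, via Weinreb amide 16 (not isolated)
Conditions: MeNH(OMe)·HCl (1.5 equiv), iPrMgCl (3.0 equiv), THF, −20 °C; then CH2=CHMgBr (3 equiv), −20 → 0 °C; inverse quench into cold 1 M HCl
Reagents that add atoms: vinylmagnesium bromide, `C=C[Mg]Br`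
Why: Ester aminolysis by the magnesium amide gives the Weinreb amide, whose chelated tetrahedral adduct with the vinyl Grignard reagent stops at the ketone stage, and the acidic inverse quench keeps the liberated amine from adding to the enone.

Step 12
Reactants: 17 (5R,6R,8E)-9-bromo-5-{(E)-[(4S)-4-bromo-3,3-dimethylcyclohexylidene]methyl}-6-[(tert-butyldimethylsilyl)oxy]-8-methylnona-1,8-dien-3-one
Product: 18 (3Z,5S,6R,8E)-9-bromo-5-{(E)-[(4S)-4-bromo-3,3-dimethylcyclohexylidene]methyl}-3,6-bis[(tert-butyldimethylsilyl)oxy]-8-methylnona-1,3,8-triene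
Conditions: TBSOTf (1.3 equiv), Et3N (2.5 equiv), CH2Cl2, −78 → 0 °C
Reagents that add atoms: tert-butyldimethylsilyl triflate, `CC(C)(C)[Si](C)(C)OS(=O)(=O)C(F)(F)F`
Why: Soft enolisation and O-silylation of the vinyl ketone at its only enolisable position gives the 2-silyloxy diene, expected Z (silyloxy cis to the C1 branch) as is usual for amine/silyl triflate enolisation of acyclic ketones.

Step 13
Reactants: 18 (3Z,5S,6R,8E)-9-bromo-5-{(E)-[(4S)-4-bromo-3,3-dimethylcyclohexylidene]methyl}-3,6-bis[(tert-butyldimethylsilyl)oxy]-8-methylnona-1,3,8-triene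
Product: 19 (1S,2R,3aS,4S,7aS)-4-bromo-1-{(E)-[(4S)-4-bromo-3,3-dimethylcyclohexylidene]methyl}-2,7-bis[(tert-butyldimethylsilyl)oxy]-3a-methyl-2,3,3a,4,5,7a-hexahydro-1H-indene
Conditions: degassed PhMe (0.01 M), BHT (10 mol %), base-washed sealed tube, 190–200 °C
Reagents that add atoms: none
Why: On heating, the (Z)-2-silyloxy diene C7a=C7–C6=C5 and the tethered (E)-bromoalkene C3a=C4 should combine in a concerted, asynchronous intramolecular [4+2] cycloaddition (type 1 intramolecular Diels–Alder reaction of a 1,6,8-nonatriene), the closest precedent being thermal cyclisations of unactivated nonatrienes to hydrindenes. The cyclopentane closes through the internal bond C7a–C3a (five-membered, tether C1–C2–C3 outside the six-electron array) and the cyclohexene through the peripheral bond C4–C5 (six-membered, the [4+2] ring itself), this second bond completing the brominated ring. Addition is suprafacial on the alkene, so the E geometry places bromine at C4 cis to the methyl at C3a without any substitution at a neopentylic carbon. The diene face is fixed by C1: allylic 1,3-strain with the cis silyloxy group at C7 holds H-1 in the diene plane, the tether carbon C2 delivers the alkene to its own face, and the cyclohexylidenemethyl group therefore ends cis to H-7a with the C2 silyloxy group on the convex side. The trans ring fusion (C3a against C7a) needs the transition state with the tether anti (exo) and methyl and bromine endo, which an internal dienophile substituent is expected to favour over the tether-endo arrangement. Chemoselectivity rests on the ring-A alkene being exocyclic, trisubstituted and only one atom from the diene, and the temperature should be tolerated because both C–Br bonds are neopentylic and no acid is present.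

Step 14
Reactants: 19 (1S,2R,3aS,4S,7aS)-4-bromo-1-{(E)-[(4S)-4-bromo-3,3-dimethylcyclohexylidene]methyl}-2,7-bis[(tert-butyldimethylsilyl)oxy]-3a-methyl-2,3,3a,4,5,7a-hexahydro-1H-indene
Product: 20 (1S,2R,3aS,4S,7aS)-4-bromo-1-{(E)-[(4S)-4-bromo-3,3-dimethylcyclohexylidene]methyl}-2-hydroxy-3a-methyloctahydro-7H-inden-7-one
Conditions: HF·pyridine, pyridine, THF, 0 °C → rt
Reagents that add atoms: none
Why: Fluoride cleaves both silyl groups, the enol ether being protonated at C6 so that the C7a stereocentre next to the new ketone is not touched, and the buffered medium avoids epimerisation.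

Step 15
Reactants: 20 (1S,2R,3aS,4S,7aS)-4-bromo-1-{(E)-[(4S)-4-bromo-3,3-dimethylcyclohexylidene]methyl}-2-hydroxy-3a-methyloctahydro-7H-inden-7-one
Product: 21 (1S,2R,3aS,4S,7R,7aS)-4-bromo-1-{(E)-[(4S)-4-bromo-3,3-dimethylcyclohexylidene]methyl}-3a,7-dimethyloctahydro-1H-indene-2,7-diol
Conditions: MeMgBr (5 equiv), CeCl3 (5 equiv), THF, −78 → −20 °C; aq. NH4Cl
Reagents that add atoms: methylmagnesium bromide, `C[Mg]Br`
Why: Organocerium 1,2-addition to the cyclohexanone, in which the axial face of C7 is blocked by the syn-axial C3a methyl so that methyl enters equatorially and the hydroxyl ends axial (7R), while the weakly basic reagent avoids enolisation toward C7a.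

## Compound list

1 | 5-methylhex-4-enoic acid | `CC(C)=CCCC(=O)O` | starting material
2 | (5S)-5-bromo-6,6-dimethyloxan-2-one | `CC1(C)OC(=O)CC[C@@H]1Br` | intermediate
3 | (3S)-3-bromo-2,2-dimethyl-6-methylideneoxane | `CC1(C)OC(=C)CC[C@@H]1Br` | intermediate
4 | (4S)-4-bromo-3,3-dimethylcyclohexan-1-one | `CC1(C)CC(=O)CC[C@@H]1Br` | intermediate
5 | 3-(trimethylsilyl)prop-2-ynal | `C[Si](C)(C)C#CC=O` | starting material
6 | (3R)-1-(trimethylsilyl)hexa-1,5-diyn-3-ol | `C[Si](C)(C)C#C[C@H](O)CC#C` | intermediate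
7 | (3R)-3-[(tert-butyldimethylsilyl)oxy]-1-(trimethylsilyl)hexa-1,5-diyne | `C[Si](C)(C)C#C[C@H](O[Si](C)(C)C(C)(C)C)CC#C` | intermediate
8 | [(1E,4R)-4-[(tert-butyldimethylsilyl)oxy]-2-methyl-6-(trimethylsilyl)hex-1-en-5-yn-1-yl]dimethylalane | `C[Si](C)(C)C#C[C@H](O[Si](C)(C)C(C)(C)C)C/C(C)=C/[Al](C)C` | intermediate
9 | (3R,5E)-6-bromo-3-[(tert-butyldimethylsilyl)oxy]-5-methyl-1-(trimethylsilyl)hex-5-en-1-yne | `C[Si](C)(C)C#C[C@H](O[Si](C)(C)C(C)(C)C)C/C(C)=C/Br` | intermediate
10 | (3R,5E)-6-bromo-3-[(tert-butyldimethylsilyl)oxy]-5-methylhex-5-en-1-yne | `C#C[C@H](O[Si](C)(C)C(C)(C)C)C/C(C)=C/Br` | intermediate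
11 | [(3R,5E)-6-bromo-3-[(tert-butyldimethylsilyl)oxy]-5-methylhex-5-en-1-yn-1-yl]lithium | `[Li]C#C[C@H](O[Si](C)(C)C(C)(C)C)C/C(C)=C/Br` | intermediate
12 | (1R,4S)-4-bromo-1-[(3R,5E)-6-bromo-3-[(tert-butyldimethylsilyl)oxy]-5-methylhex-5-en-1-yn-1-yl]-3,3-dimethylcyclohexan-1-ol | `CC1(C)C[C@@](O)(C#C[C@H](O[Si](C)(C)C(C)(C)C)C/C(C)=C/Br)CC[C@@H]1Br` | intermediate
13 | (1R,4S)-4-bromo-1-[(1E,3R,5E)-6-bromo-3-[(tert-butyldimethylsilyl)oxy]-5-methylhexa-1,5-dien-1-yl]-3,3-dimethylcyclohexan-1-ol | `CC1(C)C[C@@](O)(/C=C/[C@H](O[Si](C)(C)C(C)(C)C)C/C(C)=C/Br)CC[C@@H]1Br` | intermediate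
14 | 1-ethoxyvinyl ether (mixed ketene acetal) of 13 | `CC1(C)C[C@@](OC(=C)OCC)(/C=C/[C@H](O[Si](C)(C)C(C)(C)C)C/C(C)=C/Br)CC[C@@H]1Br` | intermediate
15 | ethyl (3R,4R,6E)-7-bromo-3-{(E)-[(4S)-4-bromo-3,3-dimethylcyclohexylidene]methyl}-4-[(tert-butyldimethylsilyl)oxy]-6-methylhept-6-enoate | `CC1(C)C/C(=C/[C@@H](CC(=O)OCC)[C@H](O[Si](C)(C)C(C)(C)C)C/C(C)=C/Br)CC[C@@H]1Br` | intermediate
16 | (3R,4R,6E)-7-bromo-3-{(E)-[(4S)-4-bromo-3,3-dimethylcyclohexylidene]methyl}-4-[(tert-butyldimethylsilyl)oxy]-N-methoxy-N,6-dimethylhept-6-enamide | `CC1(C)C/C(=C/[C@@H](CC(=O)N(C)OC)[C@H](O[Si](C)(C)C(C)(C)C)C/C(C)=C/Br)CC[C@@H]1Br` | intermediate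
17 | (5R,6R,8E)-9-bromo-5-{(E)-[(4S)-4-bromo-3,3-dimethylcyclohexylidene]methyl}-6-[(tert-butyldimethylsilyl)oxy]-8-methylnona-1,8-dien-3-one | `CC1(C)C/C(=C/[C@@H](CC(=O)C=C)[C@H](O[Si](C)(C)C(C)(C)C)C/C(C)=C/Br)CC[C@@H]1Br` | intermediate
18 | (3Z,5S,6R,8E)-9-bromo-5-{(E)-[(4S)-4-bromo-3,3-dimethylcyclohexylidene]methyl}-3,6-bis[(tert-butyldimethylsilyl)oxy]-8-methylnona-1,3,8-triene | `CC1(C)C/C(=C/[C@@H](/C=C(\O[Si](C)(C)C(C)(C)C)C=C)[C@H](O[Si](C)(C)C(C)(C)C)C/C(C)=C/Br)CC[C@@H]1Br` | intermediate
19 | (1S,2R,3aS,4S,7aS)-4-bromo-1-{(E)-[(4S)-4-bromo-3,3-dimethylcyclohexylidene]methyl}-2,7-bis[(tert-butyldimethylsilyl)oxy]-3a-methyl-2,3,3a,4,5,7a-hexahydro-1H-indene | `CC1(C)C/C(=C/[C@@H]2[C@H](O[Si](C)(C)C(C)(C)C)C[C@]3(C)[C@@H](Br)CC=C(O[Si](C)(C)C(C)(C)C)[C@@H]23)CC[C@@H]1Br` | intermediate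
20 | (1S,2R,3aS,4S,7aS)-4-bromo-1-{(E)-[(4S)-4-bromo-3,3-dimethylcyclohexylidene]methyl}-2-hydroxy-3a-methyloctahydro-7H-inden-7-one | `CC1(C)C/C(=C/[C@@H]2[C@H](O)C[C@]3(C)[C@@H](Br)CCC(=O)[C@@H]23)CC[C@@H]1Br` | intermediate
21 | (1S,2R,3aS,4S,7R,7aS)-4-bromo-1-{(E)-[(4S)-4-bromo-3,3-dimethylcyclohexylidene]methyl}-3a,7-dimethyloctahydro-1H-indene-2,7-diol | `CC1(C)C/C(=C/[C@@H]2[C@H](O)C[C@]3(C)[C@@H](Br)CC[C@@](C)(O)[C@@H]23)CC[C@@H]1Br` | target

## Step count and risks

Total step count: 15. Longest linear sequence: 12 steps (5 → 21, steps 4 to 15).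

**Step 3 (Proposed new method).** The ion pair may lose a proton to an isopropenyl ketone, or pass bromonium between molecules with erosion of enantiopurity, instead of reclosing through carbon. The fallback sets out from 2 and returns to 4. Lactone 2 is opened with Me3SiCH2MgCl/CeCl3 (THF, −78 → 0 °C, cold quench) to (3S)-3-bromo-2-methyl-7-(trimethylsilyl)-6-[(trimethylsilyl)methyl]heptane-2,6-diol F1. Peterson elimination on silica gel gives the allylsilane (3S)-3-bromo-2-methyl-6-[(trimethylsilyl)methyl]hept-6-en-2-ol F2. Ionisation of its tertiary alcohol (BF3·OEt2, CH2Cl2, −78 °C), again assisted by bromine, and capture by the allylsilane (cation–allylsilane cyclisation) give (1S)-1-bromo-2,2-dimethyl-4-methylidenecyclohexane F3. Ozonolysis (O3, CH2Cl2/MeOH, −78 °C; Me2S) returns ketone 4.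

**Step 13.** The unactivated, trisubstituted bromoalkene may fail to engage the diene below the temperature at which the triene decomposes, or the ring fusion may form with poor trans selectivity. The fallback sets out from 18 and returns at 20; it activates the dienophile and brings the bromine in afterwards.
- Alkoxycarbonylation of the vinylic bromide of 18 (Pd(OAc)2, dppf, CO 1 atm, Me3SiCH2CH2OH, Et3N, DMF, 60 °C) gives the 2-(trimethylsilyl)ethyl (E)-enoate triene F8.
- F8 should cyclise at 110–130 °C through the ester-endo, tether-exo transition state to the trans-fused 4-carboxylate adduct F9.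
- Ester enolate bromination (LDA, THF, −78 °C; BrCCl2CCl2Br) gives the α-bromo ester F10.
- Bu4NF/AcOH removes the silylethyl ester and both TBS groups to give the hydroxy keto α-bromo acid F11.
- F11 is converted into its N-hydroxypyridine-2-thione ester F12 (DCC, CH2Cl2, dark), and Barton reductive decarboxylation (visible light, t-BuSH) delivers hydrogen to the α-bromo radical from the face anti to the C3a methyl, leaving bromine equatorial and giving 20.

**Step 10.** The tertiary allylic alcohol may ionise or dehydrate under hot acid, or the two chair transition states may be poorly discriminated, eroding both the E geometry and the C1 configuration. The fallback sets out from 13 and returns at 16. Alcohol 13 is acetylated (LiHMDS, THF, −78 °C; AcCl) to acetate F4. Ireland–Claisen conditions (LDA, Me3SiCl, THF, −78 °C) give the trimethylsilyl ketene acetal F5, which rearranges on warming to room temperature to the trimethylsilyl ester F6. Aqueous work-up gives the carboxylic acid F7, and coupling with MeNH(OMe)·HCl (EDCI, iPr2NEt, CH2Cl2) gives Weinreb amide 16, which is then isolated and treated with CH2=CHMgBr as in step 11.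

## Further compounds

F1 | step 3 | (3S)-3-bromo-2-methyl-7-(trimethylsilyl)-6-[(trimethylsilyl)methyl]heptane-2,6-diol | `C[Si](C)(C)CC(O)(C[Si](C)(C)C)CC[C@@H](C(C)(C)O)Br`
F2 | step 3 | (3S)-3-bromo-2-methyl-6-[(trimethylsilyl)methyl]hept-6-en-2-ol | `C[Si](C)(C)CC(=C)CC[C@@H](C(C)(C)O)Br`
F3 | step 3 | (1S)-1-bromo-2,2-dimethyl-4-methylidenecyclohexane | `CC1(C)CC(=C)CC[C@@H]1Br`
F4 | step 10 | acetate of 13, (1R,4S)-4-bromo-1-[(1E,3R,5E)-6-bromo-3-[(tert-butyldimethylsilyl)oxy]-5-methylhexa-1,5-dien-1-yl]-3,3-dimethylcyclohexyl acetate | `CC1(C)C[C@@](OC(C)=O)(/C=C/[C@H](O[Si](C)(C)C(C)(C)C)C/C(C)=C/Br)CC[C@@H]1Br`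
F5 | step 10 | trimethylsilyl ketene acetal of F4 | `CC1(C)C[C@@](OC(=C)O[Si](C)(C)C)(/C=C/[C@H](O[Si](C)(C)C(C)(C)C)C/C(C)=C/Br)CC[C@@H]1Br`
F6 | step 10 | trimethylsilyl (3R,4R,6E)-7-bromo-3-{(E)-[(4S)-4-bromo-3,3-dimethylcyclohexylidene]methyl}-4-[(tert-butyldimethylsilyl)oxy]-6-methylhept-6-enoate | `CC1(C)C/C(=C/[C@@H](CC(=O)O[Si](C)(C)C)[C@H](O[Si](C)(C)C(C)(C)C)C/C(C)=C/Br)CC[C@@H]1Br`
F7 | step 10 | (3R,4R,6E)-7-bromo-3-{(E)-[(4S)-4-bromo-3,3-dimethylcyclohexylidene]methyl}-4-[(tert-butyldimethylsilyl)oxy]-6-methylhept-6-enoic acid | `CC1(C)C/C(=C/[C@@H](CC(=O)O)[C@H](O[Si](C)(C)C(C)(C)C)C/C(C)=C/Br)CC[C@@H]1Br`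
F8 | step 13 | analogue of 18 with CO2CH2CH2SiMe3 in place of the vinylic bromine, 2-(trimethylsilyl)ethyl (2E,5R,6S,7Z)-6-{(E)-[(4S)-4-bromo-3,3-dimethylcyclohexylidene]methyl}-5,8-bis[(tert-butyldimethylsilyl)oxy]-3-methyldeca-2,7,9-trienoate | `CC1(C)C/C(=C/[C@@H](/C=C(\O[Si](C)(C)C(C)(C)C)C=C)[C@H](O[Si](C)(C)C(C)(C)C)C/C(C)=C/C(=O)OCC[Si](C)(C)C)CC[C@@H]1Br`
F9 | step 13 | analogue of 19 with CO2CH2CH2SiMe3 at C4 (cis to the C3a methyl) in place of bromine | `CC1(C)C/C(=C/[C@@H]2[C@H](O[Si](C)(C)C(C)(C)C)C[C@]3(C)[C@@H](C(=O)OCC[Si](C)(C)C)CC=C(O[Si](C)(C)C(C)(C)C)[C@@H]23)CC[C@@H]1Br`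
F10 | step 13 | 4-bromo derivative of F9 (bromine and ester both on C4; configuration at C4 immaterial, drawn as expected) | `CC1(C)C/C(=C/[C@@H]2[C@H](O[Si](C)(C)C(C)(C)C)C[C@]3(C)[C@@](Br)(C(=O)OCC[Si](C)(C)C)CC=C(O[Si](C)(C)C(C)(C)C)[C@@H]23)CC[C@@H]1Br`
F11 | step 13 | 4-bromo-1-{(E)-[(4S)-4-bromo-3,3-dimethylcyclohexylidene]methyl}-2-hydroxy-3a-methyl-7-oxooctahydro-1H-indene-4-carboxylic acid | `CC1(C)C/C(=C/[C@@H]2[C@H](O)C[C@]3(C)[C@@](Br)(C(=O)O)CCC(=O)[C@@H]23)CC[C@@H]1Br`
F12 | step 13 | 2-thioxopyridin-1(2H)-yl ester (Barton ester) of F11 | `CC1(C)C/C(=C/[C@@H]2[C@H](O)C[C@]3(C)[C@@](Br)(C(=O)ON4C=CC=CC4=S)CCC(=O)[C@@H]23)CC[C@@H]1Br`
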